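The numbers in the tables stem from a simulated flask for substances that don't exist; scatter was added.

Percent of charge is a trap: the same amount of target per litre prints as a bigger percentage in a flask charged with less solid substrate. So set the last readings of the earlier runs beside their charges.

| flask | solid substrate | capture agent | remark | time |
|---|---|---|---|---|
| red | 2 M | 0.13 M | run made earlier |  |
| teal | 2 M | 0.24 M | run made earlier |  |
| ochre | 1.6 M | 0.10 M | run made earlier |  |
| south | 1.0 M | 0.200 M |  | 4.0 min |
| north | 2.0 M | 0.100 M |  | 4.0 min |

| run | time / min | target / % |
|---|---|---|
| red | 0.250 | 0.9 |
| red | 0.833 | 3.0 |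
| red | 1.33 | 4.8 |
| red | 2.00 | 7.0 |
| red | 3.00 | 8.3 |
| red | 4.00 | 9.5 |
| teal | 0.333 | 1.8 |
| teal | 0.500 | 2.8 |
| teal | 0.833 | 2.7 |
| teal | 1.33 | 4.1 |
| teal | 2.50 | 6.9 |
| teal | 4.00 | 8.3 |
| ochre | 0.333 | 0.8 |
| ochre | 0.667 | 4.2 |
| ochre | 1.00 | 4.2 |
| ochre | 2.00 | 7.8 |
| ochre | 4.00 | 13.4 |

(scatter of a reading: 1 percentage point)

- as a solid, counted per litre of solution: solid substrate
- the numbers in the tables scatter by 1 percentage point (one standard deviation)
- what may be going on: starting material -> open intermediate; open intermediate <-> target; open intermediate <-> isomer of the product; open intermediate -> decomposed reagent; solid substrate <-> starting material; open intermediate + capture agent -> trapped intermediate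
- at the start none of the solid substrate is in solution
- what has only dissolved of solid substrate counts as not reacted

- which one finishes higher in amount of target, in percent of the solid substrate charged ("neither" within 2 percentage points) (south / north / neither)
- amount of target at the end, in percent of the solid substrate charged, south
- amount of target at the end, in percent of the solid substrate charged, north

| run | solid substrate | capture agent | target | target per litre |
|---|---|---|---|---|
| red | 2 M | 0.13 M | 9.5% | 0.190 M |
| teal | 2 M | 0.24 M | 8.3% | 0.166 M |
| ochre | 1.6 M | 0.10 M | 13.4% | 0.214 M |

Read red against teal first: teal has 1.85 times the capture agent, yet its reading shifts by 1.2 percentage points, near the scatter of 1 point. So set the agent aside. Now read down the columns: highest over lowest, the percent column spans 1.61, and the per-litre column is narrower at 1.29. That looks like a zero-order supply, so carry one number: the target per litre at 4.0 min, the reading times the charge, averaged over the runs, 0.190 M.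

Divide it by each charge. My reckoning gives south 19.0% and north 9.51%, a gap of 9.5 points, wider than the margin of 2 points. South's charge lies below those of the runs, so its figure is the less sure, but I say south.

The forecast differs: it says north, with south at 7% (5% to 9%) and north at 13% (10.5% to 16%), reasoning of south “so its agent never runs out”.

The flasks give south: south 16.8%, north 9.05%.

    starting material → open intermediate (k = 1.07 s⁻¹)
    open intermediate ⇌ target (K = 1.91, k = 0.0680 s⁻¹)
    open intermediate ⇌ isomer of the product (K = 2.60, k = 0.0250 s⁻¹)
    open intermediate → decomposed reagent (k = 0.0314 s⁻¹)
    solid substrate ⇌ starting material, rate k5*(cs5 - [starting material]) while solid is left; crystals form when [starting material] > cs5 (solubility = 0.220 M, k = 0.0201 s⁻¹)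
    open intermediate + capture agent → trapped intermediate (k = 0.0206 L mol⁻¹ s⁻¹)

South holds 0.168 M of target per litre and north 0.181 M, against the 0.190 M carried over. At 2.00 min each has lost the same solid per litre, 0.521 M and 0.521 M. South's target stays at 16.8% mainly because target undoes into open intermediate: in a run of south without that undoing, the target reaches 58.9%. For south with 1.7 M of solid substrate, the carried number gives 11.2%, and that flask stands at 10.3%.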